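**Retrosynthetic overview**
- The target comes from the corresponding ynone by syn-semihydrogenation, which sets the Z-alkene in the last step.
- The bicyclic ynone comes from an acyclic 1,3-diketone and a vicinal tricarbonyl ester in one flask: the C4–C5 bond (Markovnikov hydroalkylation of an isopropenyl group) closes the cyclohexanone, then a C1–C7 aldol and a C5–C6 Claisen-type acylation close the cyclopentane.
- The acyclic diketone comes from (−)-limonene oxide by ring cleavage, Wittig olefination, C-acylation and γ-prenylation; its single stereocentre becomes C3 and steers C1, C5 and C7.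
- The tricarbonyl ester comes from silyl-protected 2-methylbut-3-yn-2-ol, CO2 and a phenyl bromoacetate-derived ylide (ylide acylation, then ozonolysis).
- Ring order: six-membered carbocycle first, five-membered carbocycle second, both in the same operation.

Assumption: the target is made as the open-chain (Z)-hydroxy enone exactly as drawn (it may equilibrate with its cyclic hemiketal); bicyclic locants are C1 = prenyl bridgehead, C3 = CH-prenyl, C4 = CMe2, C5 = acyl bridgehead, C6 = ring ketone, C7 = carbinol, C8 = bridging ketone.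

**Route**

Step 1
Reactants: 1 (4S)-limonene 1,2-oxide (cis/trans mixture)
Product: 2 (3S)-6-oxo-3-(prop-1-en-2-yl)heptanal
Conditions: H5IO6, THF/H2O, 0 °C → rt
Reagents that add atoms: water, O
Why: Acid-promoted opening of the epoxide to the diol and in situ periodate glycol cleavage (Malaprade reaction) unzip the ring to the keto aldehyde, and the limonene stereocentre is not involved and is carried through unchanged.

Step 2
Reactants: 2 (3S)-6-oxo-3-(prop-1-en-2-yl)heptanal
Product: 3 (5S)-8-methyl-5-(prop-1-en-2-yl)non-7-en-2-one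
Conditions: i-PrPPh3I, n-BuLi, THF, 0 °C; then 2, −78 → 0 °C
Reagents that add atoms: isopropyltriphenylphosphonium iodide, CC(C)[P+](c1ccccc1)(c1ccccc1)c1ccccc1.[I-]
Why: Wittig olefination with the non-stabilised isopropylidene ylide is selective for the aldehyde over the methyl ketone at low temperature and builds the prenyl terminus; no stereocentre is formed and the existing one (β to the aldehyde) cannot epimerise.

Step 3
Reactants: 3 (5S)-8-methyl-5-(prop-1-en-2-yl)non-7-en-2-one
Product: 4 (8S)-2,11-dimethyl-8-(prop-1-en-2-yl)dodec-10-ene-3,5-dione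
Conditions: LiN(iPr)2 (2.2 equiv), THF, −78 °C; 1-(2-methylpropanoyl)-1H-benzotriazole, −78 → 0 °C; NH4Cl
Reagents that add atoms: 1-(2-methylpropanoyl)-1H-benzotriazole, CC(C)C(=O)n1nnc2ccccc21
Why: Kinetic deprotonation at the methyl group and C-acylation of the lithium enolate by the N-acylbenzotriazole (crossed Claisen-type acylation) give the 1,3-diketone, the second equivalent of base holding the product as its enolate; no stereocentre is formed.

Step 4
Reactants: 4 (8S)-2,11-dimethyl-8-(prop-1-en-2-yl)dodec-10-ene-3,5-dione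
Product: 5 (8R)-2,11-dimethyl-6-(3-methylbut-2-en-1-yl)-8-(prop-1-en-2-yl)dodec-10-ene-3,5-dione (both C6 epimers; the descriptor at C8 changes only because the priorities change)
Conditions: LiN(iPr)2 (2.2 equiv), THF, −78 → 0 °C; prenyl bromide (1.0 equiv), −78 → 0 °C; NH4Cl
Reagents that add atoms: 1-bromo-3-methylbut-2-ene, CC(C)=CCBr
Why: γ-Alkylation of the 1,3-diketone dianion (Hauser–Harris type) takes place at the terminal CH2 enolate carbon rather than at the stabilised central carbon or the isopropyl methine; the new C6 centre forms as a mixture, which is harmless because it stays enolisable until step 9.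

Step 5
Reactants: 6 phenyl bromoacetate
Product: 8 phenyl (triphenyl-λ5-phosphanylidene)acetate, via phosphonium bromide 7 (not isolated)
Conditions: PPh3, toluene, rt; then cold 1 M NaOH, CH2Cl2, 0 °C
Reagents that add atoms: triphenylphosphine, c1ccc(cc1)P(c1ccccc1)c1ccccc1
Why: SN2 quaternisation of triphenylphosphine by the α-bromo ester and deprotonation of the acidic phosphonium salt give the ester-stabilised ylide (standard Wittig-reagent preparation); no stereocentre.

Step 6
Reactants: 9 trimethyl[(2-methylbut-3-yn-2-yl)oxy]silane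
Product: 10 lithium 4-methyl-4-[(trimethylsilyl)oxy]pent-2-ynoate
Conditions: n-BuLi, THF, −78 °C; CO2; evaporate
Reagents that add atoms: carbon dioxide, O=C=O; n-butyllithium, [Li]CCCC
Why: Deprotonation of the terminal alkyne and carboxylation of the lithium acetylide give the alkynoate, kept as its lithium salt so that the acid-labile tertiary silyl ether survives; no stereocentre.

Step 7
Reactants: 10 lithium 4-methyl-4-[(trimethylsilyl)oxy]pent-2-ynoate; 8 phenyl (triphenyl-λ5-phosphanylidene)acetate
Product: 11 phenyl 6-methyl-3-oxo-2-(triphenyl-λ5-phosphanylidene)-6-[(trimethylsilyl)oxy]hept-4-ynoate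
Conditions: EDC·HCl, DMAP (cat.), CH2Cl2, 0 °C → rt
Reagents that add atoms: none
Why: Carbodiimide activation of the carboxylate and C-acylation of the stabilised ylide (Wasserman-type keto-ylide synthesis) give the doubly stabilised acyl ylide; no stereocentre.

Step 8
Reactants: 11 phenyl 6-methyl-3-oxo-2-(triphenyl-λ5-phosphanylidene)-6-[(trimethylsilyl)oxy]hept-4-ynoate
Product: 12 phenyl 6-methyl-2,3-dioxo-6-[(trimethylsilyl)oxy]hept-4-ynoate
Conditions: O3, CH2Cl2, −78 °C; N2 purge; toluene azeotrope
Reagents that add atoms: ozone, [O-][O+]=O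
Why: Ozone cleaves the electron-rich P=C bond of the diacyl ylide much faster than it attacks the electron-poor ynone triple bond and so unveils the central carbonyl of the vicinal tricarbonyl (Wasserman ylide ozonolysis); no stereocentre.

Step 9
Reactants: 5 (8R)-2,11-dimethyl-6-(3-methylbut-2-en-1-yl)-8-(prop-1-en-2-yl)dodec-10-ene-3,5-dione; 12 phenyl 6-methyl-2,3-dioxo-6-[(trimethylsilyl)oxy]hept-4-ynoate
Product: 15 (1S,3R,5R,7S)-7-hydroxy-7-(4-hydroxy-4-methylpent-2-ynoyl)-4,4-dimethyl-1,3-bis(3-methylbut-2-en-1-yl)-5-(2-methylpropanoyl)bicyclo[3.2.1]octane-6,8-dione, via cyclohexanone diketone 13 (not isolated), via bicyclic trimethylsilyl ether 14 (not isolated)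
Conditions: a) Co(C32H46N2O2) [N,N′-bis(3,5-di-tert-butylsalicylidene)ethane-1,2-diaminato cobalt, divalent cobalt] 5 mol%, N-fluoro-2,4,6-trimethylpyridinium triflate, PhSiH3, PhCF3, rt; b) evaporate, THF, LiN(iPr)2 (3.4 equiv), −78 °C, then 12, −78 → −40 °C; c) 1 M HCl, THF, 0 °C
Reagents that add atoms: none
Why: Proposed new method: in a) hydrogen-atom transfer from a cobalt hydride to the 1,1-disubstituted isopropenyl group (faster than to the trisubstituted prenyl alkenes) gives the tertiary radical, which is oxidised (radical–polar crossover) and captured 6-exo by the central carbon of the 1,3-diketone through a chair with the prenyl group at the limonene-derived centre equatorial, forming the C4–C5 bond of cyclohexanone 13 whose two α-centres stay enolisable; in b) the dianion of 13 adds through its prenyl-bearing α′-carbon, axially and trans to that equatorial prenyl group, to the central carbonyl of 12 (aldol, C1–C7 bond) and the lithium diketonate carbon then attacks the 1,3-diaxially held phenyl ester (Claisen-type acylation, C5–C6 bond) to close the cyclopentane, which fixes C1 and C5 relative to C3, while C7 is set by the reversible aldol with the bulky ynoyl group exo and the hydroxyl endo, and c) removes the silyl group; the closest known reaction types are cobalt-catalysed Markovnikov hydrofunctionalisation of alkenes by radical–polar crossover, enolate addition to the central carbonyl of vicinal tricarbonyls, and the Effenberger α,α′-annulation of cyclohexanones with bis-acyl electrophiles.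

Step 10
Reactants: 15 (1S,3R,5R,7S)-7-hydroxy-7-(4-hydroxy-4-methylpent-2-ynoyl)-4,4-dimethyl-1,3-bis(3-methylbut-2-en-1-yl)-5-(2-methylpropanoyl)bicyclo[3.2.1]octane-6,8-dione
Product: 16 (1S,3R,5R,7S)-7-hydroxy-7-[(2Z)-4-hydroxy-4-methylpent-2-enoyl]-4,4-dimethyl-1,3-bis(3-methylbut-2-en-1-yl)-5-(2-methylpropanoyl)bicyclo[3.2.1]octane-6,8-dione (CNP0190794.1)
Conditions: H2 (1 atm), Pd/CaCO3 poisoned with Pb(OAc)2, quinoline, EtOAc, 0 °C, stopped at 1.0 equiv H2
Reagents that add atoms: none
Why: Lindlar semihydrogenation delivers both hydrogens syn to the ynone triple bond and gives the Z-enone, while the trisubstituted prenyl alkenes and the hindered ketones are left alone; no stereocentre is formed or disturbed.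

**Compound list**
1 | (4S)-1-methyl-4-(prop-1-en-2-yl)-7-oxabicyclo[4.1.0]heptane, (−)-limonene 1,2-oxide, cis/trans mixture | C=C(C)[C@@H]1CC2OC2(C)CC1 | starting material
2 | (3S)-6-oxo-3-(prop-1-en-2-yl)heptanal | O=CC[C@@H](C(C)=C)CCC(C)=O | intermediate
3 | (5S)-8-methyl-5-(prop-1-en-2-yl)non-7-en-2-one | CC(C)=CC[C@@H](C(C)=C)CCC(C)=O | intermediate
4 | (8S)-2,11-dimethyl-8-(prop-1-en-2-yl)dodec-10-ene-3,5-dione | CC(C)=CC[C@@H](C(C)=C)CCC(=O)CC(=O)C(C)C | intermediate
5 | (8R)-2,11-dimethyl-6-(3-methylbut-2-en-1-yl)-8-(prop-1-en-2-yl)dodec-10-ene-3,5-dione, C6 epimers | CC(C)=CC[C@@H](C(C)=C)CC(CC=C(C)C)C(=O)CC(=O)C(C)C | intermediate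
6 | phenyl bromoacetate | O=C(CBr)Oc1ccccc1 | starting material
7 | (2-oxo-2-phenoxyethyl)triphenylphosphonium bromide | O=C(C[P+](c1ccccc1)(c1ccccc1)c1ccccc1)Oc1ccccc1.[Br-] | intermediate
8 | phenyl (triphenyl-λ5-phosphanylidene)acetate | O=C(C=P(c1ccccc1)(c1ccccc1)c1ccccc1)Oc1ccccc1 | intermediate
9 | trimethyl[(2-methylbut-3-yn-2-yl)oxy]silane | C#CC(C)(C)O[Si](C)(C)C | starting material
10 | lithium 4-methyl-4-[(trimethylsilyl)oxy]pent-2-ynoate | CC(C)(O[Si](C)(C)C)C#CC(=O)[O-].[Li+] | intermediate
11 | phenyl 6-methyl-3-oxo-2-(triphenyl-λ5-phosphanylidene)-6-[(trimethylsilyl)oxy]hept-4-ynoate | CC(C)(O[Si](C)(C)C)C#CC(=O)C(=P(c1ccccc1)(c1ccccc1)c1ccccc1)C(=O)Oc1ccccc1 | intermediate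
12 | phenyl 6-methyl-2,3-dioxo-6-[(trimethylsilyl)oxy]hept-4-ynoate | CC(C)(O[Si](C)(C)C)C#CC(=O)C(=O)C(=O)Oc1ccccc1 | intermediate
13 | (4R)-3,3-dimethyl-4,6-bis(3-methylbut-2-en-1-yl)-2-(2-methylpropanoyl)cyclohexan-1-one, C2/C6 epimers and enol forms | CC(C)=CC[C@@H]1CC(CC=C(C)C)C(=O)C(C(=O)C(C)C)C1(C)C | intermediate
14 | (1S,3R,5R,7S)-7-hydroxy-4,4-dimethyl-1,3-bis(3-methylbut-2-en-1-yl)-7-{4-methyl-4-[(trimethylsilyl)oxy]pent-2-ynoyl}-5-(2-methylpropanoyl)bicyclo[3.2.1]octane-6,8-dione | CC(C)=CC[C@@H]1C[C@]2(CC=C(C)C)C(=O)[C@@](C(=O)C(C)C)(C(=O)[C@@]2(O)C(=O)C#CC(C)(C)O[Si](C)(C)C)C1(C)C | intermediate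
15 | (1S,3R,5R,7S)-7-hydroxy-7-(4-hydroxy-4-methylpent-2-ynoyl)-4,4-dimethyl-1,3-bis(3-methylbut-2-en-1-yl)-5-(2-methylpropanoyl)bicyclo[3.2.1]octane-6,8-dione | CC(C)=CC[C@@H]1C[C@]2(CC=C(C)C)C(=O)[C@@](C(=O)C(C)C)(C(=O)[C@@]2(O)C(=O)C#CC(C)(C)O)C1(C)C | intermediate
16 | (1S,3R,5R,7S)-7-hydroxy-7-[(2Z)-4-hydroxy-4-methylpent-2-enoyl]-4,4-dimethyl-1,3-bis(3-methylbut-2-en-1-yl)-5-(2-methylpropanoyl)bicyclo[3.2.1]octane-6,8-dione (CNP0190794.1) | CC(C)=CC[C@@H]1C[C@]2(CC=C(C)C)C(=O)[C@@](C(=O)C(C)C)(C(=O)[C@@]2(O)C(=O)/C=C\C(C)(C)O)C1(C)C | target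

**Totals**
- Total steps: 10.
- Longest linear sequence: 6 (steps 1, 2, 3, 4, 9, 10).

**Steps most likely to fail and their fallbacks**

Step 9 is the most exposed step. The hazards are:
- O-capture instead of C-capture of the tertiary cation in stage a.
- Second deprotonation at the isobutyryl methine instead of the ring α′-carbon in stage b.
- Retro-aldol to the equatorial aldolate, which can only O-acylate to a fused enol lactone instead of giving the bridged triketone.

The fallback sets out from 5 and comes back to the route at 15. Stage a is run alone and cyclohexanone 13 is isolated. TMSOTf/Et3N converts it into the bis(trimethylsilyl) dienol ether of 13 F1. Effenberger-type annulation of this with malonyl dichloride (then KOH, BnEt3NCl) gives 6,6-dimethyl-1,7-bis(3-methylbut-2-en-1-yl)-5-(2-methylpropanoyl)bicyclo[3.3.1]nonane-2,4,9-trione F2, with the same chair control. Dess–Martin periodinane/pyridine oxidises the C3 methylene to the bicyclo[3.3.1]nonane-2,3,4,9-tetraone F3. Lithiated 9 (n-BuLi, −78 °C) adds to the central C3 carbonyl, and warming triggers an α-ketol shift of the C2 acyl bond to C4. This is the ring contraction known from hop α-acids to iso-α-acids; it gives 14 and, after the acidic work-up of step 9, 15.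

Step 10 may over-reduce, isomerise to the E-enone, or give the cyclic hemiketal. The fallback sets out from 15 and comes back at 16. CrSO4 (divalent chromium) in aqueous DMF reduces the ynone to the (2E) isomer of 16 F4. Irradiation at 350 nm in benzene then moves E to Z; the Z isomer is drained from the photoequilibrium as its reversible hemiketal, which reopens to 16 on isolation.

Step 8 may give the tricarbonyl only as a stubborn hydrate, lose the silyl group, or suffer ozone attack on the alkyne. The fallback sets out from 9 and comes back at 12. Lithiated 9 is acylated with carbonyldiimidazole to 1-{4-methyl-4-[(trimethylsilyl)oxy]pent-2-ynoyl}-1H-imidazole F5. Masamune homologation with Mg(O2CCH2CO2Ph)2 gives phenyl 6-methyl-3-oxo-6-[(trimethylsilyl)oxy]hept-4-ynoate F6. Diazo transfer (4-acetamidobenzenesulfonyl azide, Et3N) gives phenyl 2-diazo-6-methyl-3-oxo-6-[(trimethylsilyl)oxy]hept-4-ynoate F7. Dimethyldioxirane in acetone at −78 °C turns the diazo carbon into the central carbonyl, giving 12 without ozone and without a phosphorus by-product.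

Further compounds
F1 | step 9 | bis(trimethylsilyl) dienol ether of 13, trimethyl{[(4R)-5,5-dimethyl-2,4-bis(3-methylbut-2-en-1-yl)-6-{2-methyl-1-[(trimethylsilyl)oxy]propylidene}cyclohex-1-en-1-yl]oxy}silane | CC(C)=CC[C@@H]1CC(CC=C(C)C)=C(O[Si](C)(C)C)C(=C(O[Si](C)(C)C)C(C)C)C1(C)C
F2 | step 9 | 6,6-dimethyl-1,7-bis(3-methylbut-2-en-1-yl)-5-(2-methylpropanoyl)bicyclo[3.3.1]nonane-2,4,9-trione, bridgeheads and C7 as in 15 | CC(C)=CC[C@@H]1C[C@]2(CC=C(C)C)C(=O)[C@@](C(=O)C(C)C)(C(=O)CC2=O)C1(C)C
F3 | step 9 | 6,6-dimethyl-1,7-bis(3-methylbut-2-en-1-yl)-5-(2-methylpropanoyl)bicyclo[3.3.1]nonane-2,3,4,9-tetraone | CC(C)=CC[C@@H]1C[C@]2(CC=C(C)C)C(=O)[C@@](C(=O)C(C)C)(C(=O)C(=O)C2=O)C1(C)C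
F4 | step 10 | (2E) isomer of 16 | CC(C)=CC[C@@H]1C[C@]2(CC=C(C)C)C(=O)[C@@](C(=O)C(C)C)(C(=O)[C@@]2(O)C(=O)/C=C/C(C)(C)O)C1(C)C
F5 | step 8 | 1-{4-methyl-4-[(trimethylsilyl)oxy]pent-2-ynoyl}-1H-imidazole | CC(C)(O[Si](C)(C)C)C#CC(=O)n1ccnc1
F6 | step 8 | phenyl 6-methyl-3-oxo-6-[(trimethylsilyl)oxy]hept-4-ynoate | CC(C)(O[Si](C)(C)C)C#CC(=O)CC(=O)Oc1ccccc1
F7 | step 8 | phenyl 2-diazo-6-methyl-3-oxo-6-[(trimethylsilyl)oxy]hept-4-ynoate | CC(C)(O[Si](C)(C)C)C#CC(=O)C(=[N+]=[N-])C(=O)Oc1ccccc1
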